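**Plan**
Retrosynthesis: the lactol C1–O bond is opened to a formyl group and a tert-butyl ester on ring B. The aryl–C(=O) and C(=O)–O bonds of the seven-membered lactone are then cut together, which removes the carbonyl carbon as CO. Last, the diaryl ether C–O bond is cut on the ring A side.
Enabling feature: in the central dioxepinone ring the ester carbonyl carbon is bonded only to the ring A carbon lying between C–CH3 and C–OAr and to the ring B oxygen ortho to the ether oxygen. It is therefore a one-carbon bridge between an aryl iodide and a phenol that the ether already holds side by side.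
Forward: ring A (2 steps) and ring B (5 steps) are made separately and joined through the ether by SNAr. The seven-membered lactone is closed next by CO insertion, and the five-membered lactol ring closes last, on acidolysis of the ester.
Stereochemistry: the only stereocentre, lactol carbon C1, first forms racemic. It is set as (S) by a catalyst-controlled acylative dynamic kinetic resolution and uncovered by an enzymatic alcoholysis that breaks none of its bonds.

Key step: step 10

Assumption: the lactol carbon of the target inverts only by way of the open formyl acid, taken to be fast with amine base and slow in dry, neutral ether at or below 0 °C, so the (S)-lactol is released in the last step and kept cold and dry.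

**Step 1**
Reactants: 1 3-fluoro-5-methylanisole
Product: 3 2-fluoro-6-methoxy-4-methylbenzaldehyde, via aryllithium 2 (not isolated)
Conditions: n-BuLi, THF, −78 °C; DMF, −78 °C to 0 °C; 1 M HCl
Reagents that add atoms: N,N-dimethylformamide, CN(C)C=O; n-butyllithium, [Li]CCCC (lithium stays only in 2)
Why: Directed ortho-metalation followed by formylation: the hydrogen between F and OMe is the most acidic one and both neighbours bind lithium, so only that carbon is lithiated, and holding 2 at −78 °C prevents loss of LiF to an aryne before DMF is added.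

**Step 2**
Reactants: 3 2-fluoro-6-methoxy-4-methylbenzaldehyde
Product: 4 2-fluoro-3-iodo-6-methoxy-4-methylbenzaldehyde
Conditions: N-iodosuccinimide, CF3CO2H, 0 °C to rt
Reagents that add atoms: N-iodosuccinimide, O=C1CCC(=O)N1I
Why: Electrophilic aromatic iodination with acid-activated N-iodosuccinimide: both free ring positions are meta to the formyl group, and the one para to OMe and next to the small fluorine should win over the one wedged between OMe and CH3.

**Step 3**
Reactants: 5 4,6-dibromoresorcinol
Product: 6 1,5-dibromo-2,4-bis[(4-methoxybenzyl)oxy]benzene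
Conditions: 4-methoxybenzyl chloride (2.2 equiv), K2CO3, DMF, 60 °C
Reagents that add atoms: 4-methoxybenzyl chloride, COc1ccc(CCl)cc1
Why: Williamson ether synthesis on both phenols; the 4-methoxybenzyl ethers stand up to organolithium and magnesium amide bases and to carbonate, and they can later be taken off oxidatively beside an aryl iodide, two aldehydes and a tert-butyl ester.

**Step 4**
Reactants: 6 1,5-dibromo-2,4-bis[(4-methoxybenzyl)oxy]benzene
Product: 9 5-bromo-2,4-bis[(4-methoxybenzyl)oxy]phenol, via aryllithium 7 (not isolated), via dimethyl boronate 8 (not isolated)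
Conditions: n-BuLi (1.0 equiv), THF, −78 °C; B(OMe)3, −78 °C to 0 °C; AcOH, 30% H2O2, 0 °C to rt
Reagents that add atoms: hydrogen peroxide, OO; n-butyllithium, [Li]CCCC (lithium stays only in 7); trimethyl borate, COB(OC)OC (its atoms stay only in 8)
Why: Bromine–lithium exchange, borylation and peroxide oxidation: the two bromines of 6 are equivalent by symmetry, so one equivalent of n-BuLi at −78 °C should exchange just one of them, and the C–Li bond is turned into C–OH by 1,2-aryl shift from boron to oxygen.

**Step 5**
Reactants: 9 5-bromo-2,4-bis[(4-methoxybenzyl)oxy]phenol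
Product: 10 1-bromo-5-(1-ethoxyethoxy)-2,4-bis[(4-methoxybenzyl)oxy]benzene (racemic at the acetal carbon)
Conditions: ethyl vinyl ether, pyridinium p-toluenesulfonate (cat.), CH2Cl2, rt
Reagents that add atoms: ethyl vinyl ether, C=COCC
Why: Acid-catalysed addition of the phenol to an enol ether (acetal protection): the ethoxyethyl ether is inert to n-BuLi, offers an extra oxygen for coordination in the later metalation and is lost in dilute acid that leaves the benzyl-type ethers and the tert-butyl ester alone.

**Step 6**
Reactants: 10 1-bromo-5-(1-ethoxyethoxy)-2,4-bis[(4-methoxybenzyl)oxy]benzene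
Product: 12 tert-butyl 5-(1-ethoxyethoxy)-2,4-bis[(4-methoxybenzyl)oxy]benzoate, via aryllithium 11 (not isolated)
Conditions: n-BuLi, THF, −78 °C; transfer into Boc2O (2 equiv), THF, −78 °C; H2O
Reagents that add atoms: di-tert-butyl dicarbonate, CC(C)(C)OC(=O)OC(=O)OC(C)(C)C; n-butyllithium, [Li]CCCC (lithium stays only in 11)
Why: Bromine–lithium exchange and C-acylation of the aryllithium with Boc2O, a standard entry to tert-butyl benzoates; inverse addition to excess Boc2O in the cold keeps the hindered ester from being attacked a second time.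

**Step 7**
Reactants: 12 tert-butyl 5-(1-ethoxyethoxy)-2,4-bis[(4-methoxybenzyl)oxy]benzoate
Product: 15 tert-butyl 2-formyl-3-hydroxy-4,6-bis[(4-methoxybenzyl)oxy]benzoate, via arylmagnesium amide 13 (not isolated), via ethoxyethyl-protected aldehyde 14 (not isolated)
Conditions: (TMP)2Mg·2LiCl (TMP = 2,2,6,6-tetramethylpiperidide), THF, 0 °C; DMF, 0 °C to rt; 1 M HCl, THF, rt
Reagents that add atoms: N,N-dimethylformamide, CN(C)C=O; magnesium bis(2,2,6,6-tetramethylpiperidide), CC1(C)CCCC(C)(C)N1[Mg]N1C(C)(C)CCCC1(C)C (its atoms stay only in 13)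
Why: Directed ortho-magnesiation with a hindered magnesium bis-amide that tolerates tert-butyl esters: the only C–H flanked by the ester and the acetal oxygen is metalated (the C–H between the two benzyloxy groups has no carbonyl to guide the base), DMF delivers the formyl group, and the acidic work-up hydrolyses the acetal to the hydrogen-bonded salicylaldehyde.

**Step 8**
Reactants: 4 2-fluoro-3-iodo-6-methoxy-4-methylbenzaldehyde; 15 tert-butyl 2-formyl-3-hydroxy-4,6-bis[(4-methoxybenzyl)oxy]benzoate
Product: 16 tert-butyl 2-formyl-3-(2-formyl-6-iodo-3-methoxy-5-methylphenoxy)-4,6-bis[(4-methoxybenzyl)oxy]benzoate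
Conditions: Cs2CO3, 4 Å molecular sieves, dry DMSO, 90 °C
Reagents that add atoms: none
Why: Nucleophilic aromatic substitution by addition–elimination: the fluorine is ortho to the formyl group, which takes up the charge of the Meisenheimer adduct, OMe and CH3 are meta to the reacting carbon and do not oppose it, and the iodine, meta to the formyl group and a poor leaving group in this mechanism, should stay in place.

**Step 9**
Reactants: 16 tert-butyl 2-formyl-3-(2-formyl-6-iodo-3-methoxy-5-methylphenoxy)-4,6-bis[(4-methoxybenzyl)oxy]benzoate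
Product: 17 tert-butyl 2-formyl-3-(2-formyl-6-iodo-3-methoxy-5-methylphenoxy)-4,6-dihydroxybenzoate
Conditions: 2,3-dichloro-5,6-dicyano-1,4-benzoquinone (DDQ, 2.5 equiv), CH2Cl2/pH 7 buffer, 0 °C to rt
Reagents that add atoms: none
Why: Oxidative cleavage of 4-methoxybenzyl ethers by hydride abstraction with DDQ and hydrolysis of the oxocarbenium ions; the near-neutral medium should spare the aryl iodide, both aldehydes, the aryl methyl ether and the tert-butyl ester, and the electron-poor ring B is not oxidised further.

**Step 10**
Reactants: 17 tert-butyl 2-formyl-3-(2-formyl-6-iodo-3-methoxy-5-methylphenoxy)-4,6-dihydroxybenzoate; 18 carbon monoxide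
Product: 19 tert-butyl 4,6-diformyl-8-hydroxy-3-methoxy-1-methyl-11-oxo-11H-dibenzo[b,e][1,4]dioxepine-7-carboxylate
Conditions: Pd(OAc)2 (10 mol %), 4,5-bis(diphenylphosphino)-9,9-dimethylxanthene (Xantphos, 12 mol %), CO (1 atm), NEt3 (3 equiv), toluene (0.01 M), 70 °C
Reagents that add atoms: carbon monoxide, [C-]#[O+]
Why: Pd(OAc)2 is reduced in situ to zerovalent palladium, which as its Xantphos complex adds oxidatively to the ring A C–I bond; CO then inserts into the aryl–palladium bond, a move favoured by the relief of crowding between the flanking CH3 and OAr groups, and the ring B phenoxide next to the ether oxygen takes over the acyl group while NEt3 binds the HI. The closest known reaction type is the palladium-catalysed aryloxycarbonylation of aryl iodides with phenols, used here in its intramolecular form as a carbonylative lactonisation. The seven-membered ring closes by 7-exo-trig attack of the phenoxide oxygen on the acyl–palladium carbon (or, equivalently, by acyl–oxygen reductive elimination from an eight-membered palladacycle), and no stereocentre is created. Of the two free phenols only the one ortho to the ether can reach the acyl carbon within the molecule; the other is para to the ether and hydrogen-bonded to the ester carbonyl, so it could react only between molecules, which the 0.01 M dilution disfavours. Two further diversions must lose out, direct aryl–oxygen coupling to a dibenzodioxin and base-induced Smiles migration of the formyl-activated ring A onto the neighbouring phenoxide: the first is outrun by CO insertion under a CO atmosphere, the second is held back by the use of an amine base in toluene at moderate temperature in place of carbonate in a dipolar solvent. The two aldehydes and the tert-butyl ester take no part.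

**Step 11**
Reactants: 19 tert-butyl 4,6-diformyl-8-hydroxy-3-methoxy-1-methyl-11-oxo-11H-dibenzo[b,e][1,4]dioxepine-7-carboxylate
Product: 21 racemic 1,4-dihydroxy-10-methoxy-8-methyl-3,7-dioxo-1,3-dihydro-7H-isobenzofuro[4,5-b][1,4]benzodioxepine-11-carbaldehyde, via open formyl acid 20 (not isolated)
Conditions: CF3CO2H/CH2Cl2, 0 °C to rt
Reagents that add atoms: none
Why: Acidolysis of the tert-butyl ester with loss of isobutene, followed by the spontaneous ring–chain tautomerism of a 2-formylbenzoic acid to its 3-hydroxyphthalide (5-exo-trig addition of the acid O–H to the formyl group); the diaryl lactone, ether and aldehyde are acid-stable and C1 is formed racemic.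

**Step 12**
Reactants: 21 racemic lactol
Product: 23 (1S)-1,4-diacetoxy-10-methoxy-8-methyl-3,7-dioxo-1,3-dihydro-7H-isobenzofuro[4,5-b][1,4]benzodioxepine-11-carbaldehyde, via racemic phenol acetate 22 (not isolated)
Conditions: Ac2O (3 equiv), i-Pr2NEt (3 equiv), (2S,3R)-3,4-dihydro-3-isopropyl-2-phenyl-2H-pyrimido[2,1-b]benzothiazole (HyperBTM, 10 mol %; its mirror image is used instead if a trial run shows the opposite sense), CH2Cl2, −20 °C
Reagents that add atoms: acetic anhydride, CC(=O)OC(C)=O
Why: Acylative dynamic kinetic resolution of a 3-hydroxyphthalide with a chiral isothiourea acyl-transfer catalyst: once the phenol has been acetylated, the amine base interconverts the two lactol enantiomers through the open formyl carboxylate while the chiral N-acetyl isothiouronium ion acetylates the (S)-lactol faster, so C1 is set by the catalyst, both enantiomers of which can be bought.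

**Step 13**
Reactants: 23 (1S)-diacetate
Product: 25 (1S)-1,4-dihydroxy-10-methoxy-8-methyl-3,7-dioxo-1,3-dihydro-7H-isobenzofuro[4,5-b][1,4]benzodioxepine-11-carbaldehyde, via (S)-lactol monoacetate 24 (not isolated)
Conditions: immobilised Burkholderia cepacia lipase, n-BuOH (6 equiv), dry Et2O/THF, 0 °C; filtration, evaporation below 0 °C
Reagents that add atoms: none
Why: Lipase-catalysed alcoholysis (acyl transfer to n-butanol), known for aryl acetates and for γ-acetoxy lactones: the serine hydrolase attacks only the two acetyl carbonyl groups, so no bond at C1 is broken and the (S)-configuration is retained, and the cold, dry, base-free ether lacks the catalysts of lactol ring opening.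

**Compound list**
1 | 3-fluoro-5-methylanisole | COc1cc(C)cc(F)c1 | starting material
2 | (2-fluoro-6-methoxy-4-methylphenyl)lithium | [Li]c1c(F)cc(C)cc1OC | intermediate
3 | 2-fluoro-6-methoxy-4-methylbenzaldehyde | COc1cc(C)cc(F)c1C=O | intermediate
4 | 2-fluoro-3-iodo-6-methoxy-4-methylbenzaldehyde | COc1cc(C)c(I)c(F)c1C=O | intermediate
5 | 4,6-dibromoresorcinol (4,6-dibromobenzene-1,3-diol) | Oc1cc(O)c(Br)cc1Br | starting material
6 | 1,5-dibromo-2,4-bis[(4-methoxybenzyl)oxy]benzene | COc1ccc(COc2cc(OCc3ccc(OC)cc3)c(Br)cc2Br)cc1 | intermediate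
7 | {5-bromo-2,4-bis[(4-methoxybenzyl)oxy]phenyl}lithium | [Li]c1cc(Br)c(OCc2ccc(OC)cc2)cc1OCc1ccc(OC)cc1 | intermediate
8 | dimethyl {5-bromo-2,4-bis[(4-methoxybenzyl)oxy]phenyl}boronate | COB(OC)c1cc(Br)c(OCc2ccc(OC)cc2)cc1OCc1ccc(OC)cc1 | intermediate
9 | 5-bromo-2,4-bis[(4-methoxybenzyl)oxy]phenol | Oc1cc(Br)c(OCc2ccc(OC)cc2)cc1OCc1ccc(OC)cc1 | intermediate
10 | 1-bromo-5-(1-ethoxyethoxy)-2,4-bis[(4-methoxybenzyl)oxy]benzene (racemic acetal) | CCOC(C)Oc1cc(Br)c(OCc2ccc(OC)cc2)cc1OCc1ccc(OC)cc1 | intermediate
11 | {5-(1-ethoxyethoxy)-2,4-bis[(4-methoxybenzyl)oxy]phenyl}lithium | CCOC(C)Oc1cc([Li])c(OCc2ccc(OC)cc2)cc1OCc1ccc(OC)cc1 | intermediate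
12 | tert-butyl 5-(1-ethoxyethoxy)-2,4-bis[(4-methoxybenzyl)oxy]benzoate | CCOC(C)Oc1cc(C(=O)OC(C)(C)C)c(OCc2ccc(OC)cc2)cc1OCc1ccc(OC)cc1 | intermediate
13 | aryl(2,2,6,6-tetramethylpiperidido)magnesium, Mg on the carbon between ester and acetal oxygen of 12 | CCOC(C)Oc1c([Mg]N2C(C)(C)CCCC2(C)C)c(C(=O)OC(C)(C)C)c(OCc2ccc(OC)cc2)cc1OCc1ccc(OC)cc1 | intermediate
14 | tert-butyl 3-(1-ethoxyethoxy)-2-formyl-4,6-bis[(4-methoxybenzyl)oxy]benzoate | CCOC(C)Oc1c(C=O)c(C(=O)OC(C)(C)C)c(OCc2ccc(OC)cc2)cc1OCc1ccc(OC)cc1 | intermediate
15 | tert-butyl 2-formyl-3-hydroxy-4,6-bis[(4-methoxybenzyl)oxy]benzoate | CC(C)(C)OC(=O)c1c(C=O)c(O)c(OCc2ccc(OC)cc2)cc1OCc1ccc(OC)cc1 | intermediate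
16 | tert-butyl 2-formyl-3-(2-formyl-6-iodo-3-methoxy-5-methylphenoxy)-4,6-bis[(4-methoxybenzyl)oxy]benzoate | COc1cc(C)c(I)c(Oc2c(OCc3ccc(OC)cc3)cc(OCc3ccc(OC)cc3)c(C(=O)OC(C)(C)C)c2C=O)c1C=O | intermediate
17 | tert-butyl 2-formyl-3-(2-formyl-6-iodo-3-methoxy-5-methylphenoxy)-4,6-dihydroxybenzoate | COc1cc(C)c(I)c(Oc2c(O)cc(O)c(C(=O)OC(C)(C)C)c2C=O)c1C=O | intermediate
18 | carbon monoxide | [C-]#[O+] | starting material
19 | tert-butyl 4,6-diformyl-8-hydroxy-3-methoxy-1-methyl-11-oxo-11H-dibenzo[b,e][1,4]dioxepine-7-carboxylate | COc1cc(C)c2c(c1C=O)Oc1c(cc(O)c(C(=O)OC(C)(C)C)c1C=O)OC2=O | intermediate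
20 | 4,6-diformyl-8-hydroxy-3-methoxy-1-methyl-11-oxo-11H-dibenzo[b,e][1,4]dioxepine-7-carboxylic acid | COc1cc(C)c2c(c1C=O)Oc1c(cc(O)c(C(=O)O)c1C=O)OC2=O | intermediate
21 | racemic 1,4-dihydroxy-10-methoxy-8-methyl-3,7-dioxo-1,3-dihydro-7H-isobenzofuro[4,5-b][1,4]benzodioxepine-11-carbaldehyde | COc1cc(C)c2c(c1C=O)Oc1c(cc(O)c3c1C(O)OC3=O)OC2=O | intermediate
22 | racemic 4-acetoxy-1-hydroxy analogue of 21 (phenol acetate, free lactol) | COc1cc(C)c2c(c1C=O)Oc1c(cc(OC(C)=O)c3c1C(O)OC3=O)OC2=O | intermediate
23 | (1S)-1,4-diacetoxy-10-methoxy-8-methyl-3,7-dioxo-1,3-dihydro-7H-isobenzofuro[4,5-b][1,4]benzodioxepine-11-carbaldehyde | COc1cc(C)c2c(c1C=O)Oc1c(cc(OC(C)=O)c3c1[C@@H](OC(C)=O)OC3=O)OC2=O | intermediate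
24 | (1S)-1-acetoxy-4-hydroxy-10-methoxy-8-methyl-3,7-dioxo-1,3-dihydro-7H-isobenzofuro[4,5-b][1,4]benzodioxepine-11-carbaldehyde | COc1cc(C)c2c(c1C=O)Oc1c(cc(O)c3c1[C@@H](OC(C)=O)OC3=O)OC2=O | intermediate
25 | (1S)-1,4-dihydroxy-10-methoxy-8-methyl-3,7-dioxo-1,3-dihydro-7H-isobenzofuro[4,5-b][1,4]benzodioxepine-11-carbaldehyde | COc1cc(C)c2c(c1C=O)Oc1c(cc(O)c3c1[C@@H](O)OC3=O)OC2=O | target

**Step count**
Total steps: 13. Longest linear sequence: 11 steps (from 5 to 25, steps 3 to 13).

**Steps most likely to fail**

Step 13. The freed lactol may open to the formyl acid and close again while the second acetate is still being cleaved or during isolation, so that the configuration set in step 12 erodes. Slow acceptance of the bulky (S)-ester by the enzyme would lengthen this exposure. The fallback, which also bypasses step 12, sets out from racemic lactol 21. The enantiomers are separated physically by preparative chromatography on an immobilised amylose carbamate phase with a neutral aprotic eluent at about −20 °C. The (S)-fraction is crystallised at once from the cold eluate. The (R)-lactol F1 is re-equilibrated to 21 with a trace of NEt3 and recycled. The route is rejoined at 25.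

Step 10. Oxidative addition to the di-ortho-substituted iodide and capture of the crowded acyl–palladium may be slow. Smiles migration of ring A onto the neighbouring phenoxide, hydrodeiodination or acylation between molecules could then take over. The fallback sets out from 16, in which both phenols are still masked. The same CO carbon is put in by an intermolecular aryloxycarbonylation with pentafluorophenol (Pd(OAc)2, Xantphos, CO, NEt3, toluene) to give the protected pentafluorophenyl ester F2. DDQ then frees the phenols to give the dihydroxy active ester F3. This closes to the lactone by transesterification in dilute CH2Cl2 with i-Pr2NEt at room temperature. The route is rejoined at 19.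

Step 8. Addition of the hindered, formyl-conjugated phenoxide to a carbon flanked by iodine and formyl may need temperatures at which the aldehydes and the ester degrade. The fallback uses a stronger activating group and sets out from 3 and 15.
- Nitration of 3 (KNO3, H2SO4, 0 °C, para to OMe) gives 2-fluoro-6-methoxy-4-methyl-3-nitrobenzaldehyde F4.
- Its fluorine is ortho to both NO2 and CHO and should be displaced by 15 with K2CO3 in DMF near room temperature, giving the nitro diaryl ether F5.
- Reduction with Fe powder and NH4Cl in aqueous ethanol gives the amino diaryl ether F6.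
- An aprotic Sandmeyer iodination (t-BuONO, CH2I2, MeCN) gives the iodide, and the route is rejoined at 16.

**Further compounds**
F1 | step 13 | (1R)-1,4-dihydroxy-10-methoxy-8-methyl-3,7-dioxo-1,3-dihydro-7H-isobenzofuro[4,5-b][1,4]benzodioxepine-11-carbaldehyde (enantiomer of 25) | COc1cc(C)c2c(c1C=O)Oc1c(cc(O)c3c1[C@H](O)OC3=O)OC2=O
F2 | step 10 | pentafluorophenyl 2-{3-(tert-butoxycarbonyl)-2-formyl-4,6-bis[(4-methoxybenzyl)oxy]phenoxy}-3-formyl-4-methoxy-6-methylbenzoate | COc1cc(C)c(C(=O)Oc2c(F)c(F)c(F)c(F)c2F)c(Oc2c(OCc3ccc(OC)cc3)cc(OCc3ccc(OC)cc3)c(C(=O)OC(C)(C)C)c2C=O)c1C=O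
F3 | step 10 | pentafluorophenyl 2-[3-(tert-butoxycarbonyl)-2-formyl-4,6-dihydroxyphenoxy]-3-formyl-4-methoxy-6-methylbenzoate | COc1cc(C)c(C(=O)Oc2c(F)c(F)c(F)c(F)c2F)c(Oc2c(O)cc(O)c(C(=O)OC(C)(C)C)c2C=O)c1C=O
F4 | step 8 | 2-fluoro-6-methoxy-4-methyl-3-nitrobenzaldehyde | COc1cc(C)c([N+](=O)[O-])c(F)c1C=O
F5 | step 8 | tert-butyl 2-formyl-3-(2-formyl-3-methoxy-5-methyl-6-nitrophenoxy)-4,6-bis[(4-methoxybenzyl)oxy]benzoate | COc1cc(C)c([N+](=O)[O-])c(Oc2c(OCc3ccc(OC)cc3)cc(OCc3ccc(OC)cc3)c(C(=O)OC(C)(C)C)c2C=O)c1C=O
F6 | step 8 | tert-butyl 3-(6-amino-2-formyl-3-methoxy-5-methylphenoxy)-2-formyl-4,6-bis[(4-methoxybenzyl)oxy]benzoate | COc1cc(C)c(N)c(Oc2c(OCc3ccc(OC)cc3)cc(OCc3ccc(OC)cc3)c(C(=O)OC(C)(C)C)c2C=O)c1C=O
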